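**Retrosynthetic overview**
1. Target 25 comes from cyclononene 24 by hydroxyl-directed epoxidation of C8=C9; 24 comes from lactone 23 by ring-closing metathesis (the nine-membered ring is closed second).
2. 23 comes from the open-chain ester 21 by closing the δ-lactone at the ring-fusion bond C4a–C11a: an intramolecular palladium-catalysed allyl–allyl coupling of an allyl boronate (C19–B, C11=C11a) with a vinyl oxirane (C4a=C4, oxirane C12–C13).
3. Enabling feature: C4a–C11a is the central bond of the 1,5-diene C19=C11–C11a–C4a–C4=C12 (exocyclic methylene on the cyclononane, exocyclic alkylidene on the lactone), and C13 carries a hydroxyl one atom further out. Both fusion carbons are therefore allyl termini, and the C13–OH is the trace of an oxirane leaving group.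
4. 21 comes from acid 20 and alcohol 6 (Mitsunobu). 20 is built from (S)-linalool (C5–C8 and the C7 stereocentre) via an ynoate, hydrostannation/Stille coupling and two reagent-controlled Shi epoxidations; 6 comes from propargyl alcohol and allyl bromide.
5. Ring order: side-chain oxiranes before the union; δ-lactone (step 15); cyclononene (step 16); ring oxirane last (step 17).

Key step: step 15

Remark (assumption and numbering): (S)-(+)-linalool and both enantiomers of the fructose-derived Shi ketone are taken as purchasable; atoms are numbered lactone C1–O2–C3(=O)–C4–C4a, carbocycle C5–C11 and C11a, side chain C12–C15, exocyclic methylene C19 on C11.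

**Route**

Step 1
Reactants: 1 prop-2-yn-1-ol; 2 3-bromoprop-1-ene
Product: 3 hex-5-en-2-yn-1-ol
Conditions: CuI (10 mol %), K2CO3, Bu4NCl (cat.), DMF, rt
Reagents that add atoms: none
Why: Copper-catalysed allylation of the terminal alkyne (acetylide SN2 coupling) should give the skipped enyne without touching the free hydroxyl; no stereocentre is formed.

Step 2
Reactants: 3 hex-5-en-2-yn-1-ol
Product: 5 (2Z)-3-iodohexa-2,5-dien-1-ol, via cyclic alkenylalanate 4 (not isolated)
Conditions: NaAlH2(OCH2CH2OMe)2 (Red-Al), THF, 0 °C; then I2, −78 → 0 °C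
Reagents that add atoms: iodine, II
Why: Hydroxyl-directed trans-hydroalumination of the propargylic alcohol places aluminium on C3 in a five-membered alanate, and iodinolysis with retention should give the (Z)-3-iodo allylic alcohol, which fixes the geometry of the trisubstituted alkene.

Step 3
Reactants: 5 (2Z)-3-iodohexa-2,5-dien-1-ol
Product: 6 (2E)-3-[(4,4,5,5-tetramethyl-1,3,2-dioxaborolan-2-yl)methyl]hexa-2,5-dien-1-ol
Conditions: CH2(Bpin)2, Pd[P(t-Bu)3]2 (5 mol %), aq. KOH, 1,4-dioxane, rt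
Reagents that add atoms: bis[(pinacolato)boryl]methane, C(B1OC(C)(C)C(C)(C)O1)B1OC(C)(C)C(C)(C)O1
Why: Chemoselective Suzuki–Miyaura coupling of the alkenyl iodide with one boron of the geminal diboryl reagent proceeds with retention, so the CH2B group should end cis to CH2OH (the allyl boronate formed is far less reactive than the diboryl reagent).

Step 4
Reactants: 7 (3S)-3,7-dimethylocta-1,6-dien-3-ol
Product: 8 {[(3S)-3,7-dimethylocta-1,6-dien-3-yl]oxy}triethylsilane
Conditions: Et3SiOTf, 2,6-lutidine, CH2Cl2, −78 → 0 °C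
Reagents that add atoms: triethylsilyl trifluoromethanesulfonate, CC[Si](CC)(CC)OS(=O)(=O)C(F)(F)F
Why: Silyl triflate silylation of the tertiary alcohol; the stereocentre (later C7) comes from the chiral pool and is not touched.

Step 5
Reactants: 8 {[(3S)-3,7-dimethylocta-1,6-dien-3-yl]oxy}triethylsilane
Product: 10 (4S)-4-methyl-4-[(triethylsilyl)oxy]hex-5-enal, via ozonide 9 (not isolated)
Conditions: O3 (1 equiv, Sudan Red 7B end-point), CH2Cl2, −78 °C; then PPh3
Reagents that add atoms: ozone, [O-][O+]=O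
Why: Chemoselective ozonolysis: the electron-rich trisubstituted alkene should react well before the vinyl group on the quaternary carbon, and reduction of the ozonide gives the aldehyde (C4a).

Step 6
Reactants: 10 (4S)-4-methyl-4-[(triethylsilyl)oxy]hex-5-enal
Product: 11 triethyl{[(3S)-3-methylhept-1-en-6-yn-3-yl]oxy}silane
Conditions: MeC(O)C(N2)P(O)(OMe)2, K2CO3, MeOH, 0 °C → rt
Reagents that add atoms: dimethyl (1-diazo-2-oxopropyl)phosphonate, COP(=O)(OC)C(=[N+]=[N-])C(C)=O
Why: Seyferth–Gilbert homologation with the Ohira–Bestmann reagent converts the aldehyde into the terminal alkyne under mild carbonate conditions that the silyl ether tolerates.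

Step 7
Reactants: 11 triethyl{[(3S)-3-methylhept-1-en-6-yn-3-yl]oxy}silane
Product: 13 2-(trimethylsilyl)ethyl (6S)-6-methyl-6-[(triethylsilyl)oxy]oct-7-en-2-ynoate, via lithium acetylide 12 (not isolated)
Conditions: n-BuLi, THF, −78 °C; then ClCO2CH2CH2SiMe3, −78 → 0 °C
Reagents that add atoms: 2-(trimethylsilyl)ethyl chloroformate, C[Si](C)(C)CCOC(=O)Cl
Why: Acylation of the lithium acetylide with the chloroformate gives the ynoate (C3) as a fluoride-labile ester.

Step 8
Reactants: 13 2-(trimethylsilyl)ethyl (6S)-6-methyl-6-[(triethylsilyl)oxy]oct-7-en-2-ynoate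
Product: 14 2-(trimethylsilyl)ethyl (2E,6S)-6-methyl-2-(tributylstannyl)-6-[(triethylsilyl)oxy]octa-2,7-dienoate
Conditions: Bu3SnH, Pd(PPh3)4 (2 mol %), THF, 0 °C → rt
Reagents that add atoms: tributyltin hydride, CCCC[SnH](CCCC)CCCC
Why: Palladium-catalysed syn-hydrostannation of the ynoate places tin α to the ester, which sets the enoate geometry with the C5 chain cis to the ester (H-4a cis to tin).

Step 9
Reactants: 15 3-methylbut-2-enal
Product: 16 (1E)-1-iodo-4-methylpenta-1,3-diene
Conditions: CrCl2, CHI3, THF, 0 °C, dark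
Reagents that add atoms: iodoform, IC(I)I
Why: Takai olefination should give the (E)-iodoalkene (C12=C13).

Step 10
Reactants: 14 2-(trimethylsilyl)ethyl (2E,6S)-6-methyl-2-(tributylstannyl)-6-[(triethylsilyl)oxy]octa-2,7-dienoate; 16 (1E)-1-iodo-4-methylpenta-1,3-diene
Product: 17 2-(trimethylsilyl)ethyl (2Z,6S)-6-methyl-2-[(1E)-4-methylpenta-1,3-dien-1-yl]-6-[(triethylsilyl)oxy]octa-2,7-dienoate
Conditions: Pd2(dba)3 (2.5 mol %), AsPh3 (10 mol %), CuI (10 mol %), NMP, 40 °C
Reagents that add atoms: none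
Why: Copper-assisted Stille coupling forms C4–C12 with retention at both partners, so the C5 chain stays cis to the ester and C12=C13 stays E.

Step 11
Reactants: 17 2-(trimethylsilyl)ethyl (2Z,6S)-6-methyl-2-[(1E)-4-methylpenta-1,3-dien-1-yl]-6-[(triethylsilyl)oxy]octa-2,7-dienoate
Product: 18 2-(trimethylsilyl)ethyl (2Z,6S)-2-{(E)-2-[(2S)-3,3-dimethyloxiran-2-yl]ethenyl}-6-methyl-6-[(triethylsilyl)oxy]octa-2,7-dienoate
Conditions: ent-Shi ketone (L-fructose-derived, 30 mol %), Oxone (2KHSO5·KHSO4·K2SO4, 1.3 equiv), K2CO3, Bu4NHSO4 (cat.), MeCN–CH2(OMe)2 / aq. Na2B4O7 buffer, −10 °C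
Reagents that add atoms: potassium peroxymonosulfate, [K+].[O-]S(=O)(=O)OO
Why: Shi asymmetric epoxidation: the chiral dioxirane attacks the most electron-rich, distal trisubstituted C14=C15 alkene, and the enantiomeric ketone sets C14 as S by reagent control.

Step 12
Reactants: 18 2-(trimethylsilyl)ethyl (2Z,6S)-2-{(E)-2-[(2S)-3,3-dimethyloxiran-2-yl]ethenyl}-6-methyl-6-[(triethylsilyl)oxy]octa-2,7-dienoate
Product: 19 2-(trimethylsilyl)ethyl (2Z,6S)-2-{(2R,3S)-3-[(2S)-3,3-dimethyloxiran-2-yl]oxiran-2-yl}-6-methyl-6-[(triethylsilyl)oxy]octa-2,7-dienoate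
Conditions: Shi ketone (D-fructose-derived, 50 mol %), Oxone (2KHSO5·KHSO4·K2SO4), K2CO3, Bu4NHSO4 (cat.), MeCN–CH2(OMe)2 / aq. Na2B4O7 buffer, 0 °C
Reagents that add atoms: potassium peroxymonosulfate, [K+].[O-]S(=O)(=O)OO
Why: A second Shi epoxidation, now with the natural ketone, should oxidise the trans-disubstituted C12=C13 alkene (the enoate alkene is electron-poor, the vinyl group monosubstituted and hindered) and set C12 (R) and C13 (S) by reagent control, opposite in sense to C14 as the erythro C13/C14 relationship requires.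

Step 13
Reactants: 19 2-(trimethylsilyl)ethyl (2Z,6S)-2-{(2R,3S)-3-[(2S)-3,3-dimethyloxiran-2-yl]oxiran-2-yl}-6-methyl-6-[(triethylsilyl)oxy]octa-2,7-dienoate
Product: 20 (2Z,6S)-2-{(2R,3S)-3-[(2S)-3,3-dimethyloxiran-2-yl]oxiran-2-yl}-6-hydroxy-6-methylocta-2,7-dienoic acid
Conditions: Bu4NF (3 equiv), THF, 0 °C → rt; AcOH quench
Reagents that add atoms: none
Why: Fluoride-induced β-elimination of the 2-(trimethylsilyl)ethyl ester and cleavage of the triethylsilyl ether free the acid and the C7 hydroxyl under non-acidic conditions that both oxiranes should survive.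

Step 14
Reactants: 20 (2Z,6S)-2-{(2R,3S)-3-[(2S)-3,3-dimethyloxiran-2-yl]oxiran-2-yl}-6-hydroxy-6-methylocta-2,7-dienoic acid; 6 (2E)-3-[(4,4,5,5-tetramethyl-1,3,2-dioxaborolan-2-yl)methyl]hexa-2,5-dien-1-ol
Product: 21 (2E)-3-[(4,4,5,5-tetramethyl-1,3,2-dioxaborolan-2-yl)methyl]hexa-2,5-dien-1-yl (2Z,6S)-2-{(2R,3S)-3-[(2S)-3,3-dimethyloxiran-2-yl]oxiran-2-yl}-6-hydroxy-6-methylocta-2,7-dienoate
Conditions: PPh3, i-PrO2CN=NCO2i-Pr, toluene, 0 °C
Reagents that add atoms: none
Why: Mitsunobu esterification: the carboxylate displaces the activated primary allylic alcohol at C1, the tertiary C7 hydroxyl is inert, and no acyl activation occurs that could lactonise onto it.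

Step 15
Reactants: 21 (2E)-3-[(4,4,5,5-tetramethyl-1,3,2-dioxaborolan-2-yl)methyl]hexa-2,5-dien-1-yl (2Z,6S)-2-{(2R,3S)-3-[(2S)-3,3-dimethyloxiran-2-yl]oxiran-2-yl}-6-hydroxy-6-methylocta-2,7-dienoate
Product: 23 (3E,4S,5R)-3-{(2S)-2-[(2S)-3,3-dimethyloxiran-2-yl]-2-hydroxyethylidene}-4-[(3S)-3-hydroxy-3-methylpent-4-en-1-yl]-5-(penta-1,4-dien-2-yl)oxan-2-one, via pinacol borate 22 (not isolated)
Conditions: Pd2(dba)3 (2.5 mol %), 1,2-(Ph2P)2C6H4 (6 mol %), THF (0.01 M), 25 °C; then aq. NH4Cl
Reagents that add atoms: none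
Why: Proposed new method: zerovalent palladium opens the vinyl oxirane at C12 with inversion to a zwitterionic π-allyl complex (C4a–C4–C12), the C13 alkoxide binds boron and passes the C19–C11=C11a allyl group to palladium, and 3,3′-reductive elimination of the bis(allyl)palladium joins C11a to C4a; the closest known reaction type is the palladium-catalysed allyl–allyl cross-coupling of allyl boronates with allylic electrophiles, together with the base-free coupling of vinyl oxiranes with organoboron reagents. The δ-lactone (C11a–C1–O2–C3–C4–C4a) is closed 6-endo with respect to the enoate through the ester tether, which is feasible because the bond forms inside a chair-like seven-membered array on palladium and not by in-plane attack. C4a is set by the (12R)-oxirane (palladium anti to the C–O bond, new bond on the palladium face, net anti-SN2′), and C11a follows because the tether and the metal bridge force C5 (cis to the ester on the enoate) and C11 anti across the new bond, which is the trans fusion. The E geometry of C4=C12 arises because C13 sits anti on the π-allyl, turned away from the ester toward H-4a; C13 keeps its configuration as the borate and C11=C19 is created by the allyl transposition. The step needs bond formation at C4a and not at C12, and it must outrun ionisation of the allylic C1–O ester and return of the alkoxide to carbon; the hindered, oxygen-flanked C12 terminus, the far faster ionisation of a vinyl oxirane and the rapid boron–oxygen transfer are what should secure this.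

Step 16
Reactants: 23 (3E,4S,5R)-3-{(2S)-2-[(2S)-3,3-dimethyloxiran-2-yl]-2-hydroxyethylidene}-4-[(3S)-3-hydroxy-3-methylpent-4-en-1-yl]-5-(penta-1,4-dien-2-yl)oxan-2-one
Product: 24 (4E,4aS,7S,8Z,11aR)-4-{(2S)-2-[(2S)-3,3-dimethyloxiran-2-yl]-2-hydroxyethylidene}-7-hydroxy-7-methyl-11-methylidene-4,4a,5,6,7,10,11,11a-octahydro-1H-cyclonona[c]pyran-3-one
Conditions: second-generation Hoveyda–Grubbs catalyst (10 mol %), 1,4-benzoquinone (20 mol %), toluene (1 mM), 80 °C
Reagents that add atoms: none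
Why: Ring-closing metathesis of the two monosubstituted alkenes on the trans-disubstituted lactone template: the catalyst should load at the unhindered allyl terminus (C9), from which closure onto the C8 vinyl group is the only productive path, and the nine-membered ring can only hold the Z alkene.

Step 17
Reactants: 24 (4E,4aS,7S,8Z,11aR)-4-{(2S)-2-[(2S)-3,3-dimethyloxiran-2-yl]-2-hydroxyethylidene}-7-hydroxy-7-methyl-11-methylidene-4,4a,5,6,7,10,11,11a-octahydro-1H-cyclonona[c]pyran-3-one
Product: 25 (4E,4aS,7S,8R,9R,11aR)-4-{(2S)-2-[(2S)-3,3-dimethyloxiran-2-yl]-2-hydroxyethylidene}-8,9-epoxy-7-hydroxy-7-methyl-11-methylidenedecahydro-1H-cyclonona[c]pyran-3-one (target)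
Conditions: VO(acac)2 (5 mol %), t-BuOOH, CH2Cl2, 0 °C
Reagents that add atoms: tert-butyl hydroperoxide, CC(C)(C)OO
Why: Vanadium-catalysed hydroxyl-directed epoxidation should deliver oxygen to the face of the cis C8=C9 alkene syn to the tertiary C7 hydroxyl (C8 R, C9 R), while the C11 methylene has no allylic hydroxyl and the C4=C12 alkene next to C13–OH is deactivated by the lactone carbonyl.

**Compound list**
1 | prop-2-yn-1-ol | OCC#C | starting material
2 | 3-bromoprop-1-ene | C=CCBr | starting material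
3 | hex-5-en-2-yn-1-ol | OCC#CCC=C | intermediate
4 | sodium 2,2-bis(2-methoxyethoxy)-3-(prop-2-en-1-yl)-2,5-dihydro-1,2-oxaaluminol-2-uide (cyclic alkenylalanate) | [Na+].COCCO[Al-]1(OCCOC)OCC=C1CC=C | intermediate
5 | (2Z)-3-iodohexa-2,5-dien-1-ol | OC/C=C(\I)CC=C | intermediate
6 | (2E)-3-[(4,4,5,5-tetramethyl-1,3,2-dioxaborolan-2-yl)methyl]hexa-2,5-dien-1-ol (CH2B cis to CH2OH) | OC/C=C(\CB1OC(C)(C)C(C)(C)O1)CC=C | intermediate
7 | (3S)-3,7-dimethylocta-1,6-dien-3-ol ((S)-linalool) | C=C[C@@](C)(O)CCC=C(C)C | starting material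
8 | {[(3S)-3,7-dimethylocta-1,6-dien-3-yl]oxy}triethylsilane | C=C[C@@](C)(O[Si](CC)(CC)CC)CCC=C(C)C | intermediate
9 | triethyl{[(3S)-5-(5,5-dimethyl-1,2,4-trioxolan-3-yl)-3-methylpent-1-en-3-yl]oxy}silane (ozonide) | C=C[C@@](C)(O[Si](CC)(CC)CC)CCC1OOC(C)(C)O1 | intermediate
10 | (4S)-4-methyl-4-[(triethylsilyl)oxy]hex-5-enal | C=C[C@@](C)(O[Si](CC)(CC)CC)CCC=O | intermediate
11 | triethyl{[(3S)-3-methylhept-1-en-6-yn-3-yl]oxy}silane | C=C[C@@](C)(O[Si](CC)(CC)CC)CCC#C | intermediate
12 | lithium acetylide of 11 | C=C[C@@](C)(O[Si](CC)(CC)CC)CCC#C[Li] | intermediate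
13 | 2-(trimethylsilyl)ethyl (6S)-6-methyl-6-[(triethylsilyl)oxy]oct-7-en-2-ynoate | C=C[C@@](C)(O[Si](CC)(CC)CC)CCC#CC(=O)OCC[Si](C)(C)C | intermediate
14 | 2-(trimethylsilyl)ethyl (2E,6S)-6-methyl-2-(tributylstannyl)-6-[(triethylsilyl)oxy]octa-2,7-dienoate | C=C[C@@](C)(O[Si](CC)(CC)CC)CC/C=C(/[Sn](CCCC)(CCCC)CCCC)C(=O)OCC[Si](C)(C)C | intermediate
15 | 3-methylbut-2-enal | CC(C)=CC=O | starting material
16 | (1E)-1-iodo-4-methylpenta-1,3-diene | I/C=C/C=C(C)C | intermediate
17 | 2-(trimethylsilyl)ethyl (2Z,6S)-6-methyl-2-[(1E)-4-methylpenta-1,3-dien-1-yl]-6-[(triethylsilyl)oxy]octa-2,7-dienoate | C=C[C@@](C)(O[Si](CC)(CC)CC)CC/C=C(/C=C/C=C(C)C)C(=O)OCC[Si](C)(C)C | intermediate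
18 | 2-(trimethylsilyl)ethyl (2Z,6S)-2-{(E)-2-[(2S)-3,3-dimethyloxiran-2-yl]ethenyl}-6-methyl-6-[(triethylsilyl)oxy]octa-2,7-dienoate | C=C[C@@](C)(O[Si](CC)(CC)CC)CC/C=C(/C=C/[C@@H]1OC1(C)C)C(=O)OCC[Si](C)(C)C | intermediate
19 | 2-(trimethylsilyl)ethyl (2Z,6S)-2-{(2R,3S)-3-[(2S)-3,3-dimethyloxiran-2-yl]oxiran-2-yl}-6-methyl-6-[(triethylsilyl)oxy]octa-2,7-dienoate | C=C[C@@](C)(O[Si](CC)(CC)CC)CC/C=C(/[C@H]1O[C@@H]1[C@@H]2OC2(C)C)C(=O)OCC[Si](C)(C)C | intermediate
20 | (2Z,6S)-2-{(2R,3S)-3-[(2S)-3,3-dimethyloxiran-2-yl]oxiran-2-yl}-6-hydroxy-6-methylocta-2,7-dienoic acid | C=C[C@@](C)(O)CC/C=C(/[C@H]1O[C@@H]1[C@@H]2OC2(C)C)C(O)=O | intermediate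
21 | (2E)-3-[(4,4,5,5-tetramethyl-1,3,2-dioxaborolan-2-yl)methyl]hexa-2,5-dien-1-yl ester of 20 | C=C[C@@](C)(O)CC/C=C(/[C@H]1O[C@@H]1[C@@H]2OC2(C)C)C(=O)OC/C=C(\CB1OC(C)(C)C(C)(C)O1)CC=C | intermediate
22 | pinacol borate of 23 at the C13 oxygen | C=C(CC=C)[C@@H]1COC(=O)/C(=C/[C@H](OB2OC(C)(C)C(C)(C)O2)[C@@H]2OC2(C)C)[C@H]1CC[C@](C)(O)C=C | intermediate
23 | (3E,4S,5R)-3-{(2S)-2-[(2S)-3,3-dimethyloxiran-2-yl]-2-hydroxyethylidene}-4-[(3S)-3-hydroxy-3-methylpent-4-en-1-yl]-5-(penta-1,4-dien-2-yl)oxan-2-one | C=C(CC=C)[C@@H]1COC(=O)/C(=C/[C@H](O)[C@@H]2OC2(C)C)[C@H]1CC[C@](C)(O)C=C | intermediate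
24 | (4E,4aS,7S,8Z,11aR)-4-{(2S)-2-[(2S)-3,3-dimethyloxiran-2-yl]-2-hydroxyethylidene}-7-hydroxy-7-methyl-11-methylidene-4,4a,5,6,7,10,11,11a-octahydro-1H-cyclonona[c]pyran-3-one | C=C1C/C=C\[C@@](C)(O)CC[C@@H]2/C(=C\[C@H](O)[C@@H]3OC3(C)C)C(=O)OC[C@@H]12 | intermediate
25 | (4E,4aS,7S,8R,9R,11aR)-4-{(2S)-2-[(2S)-3,3-dimethyloxiran-2-yl]-2-hydroxyethylidene}-8,9-epoxy-7-hydroxy-7-methyl-11-methylidenedecahydro-1H-cyclonona[c]pyran-3-one | C=C1C[C@H]2O[C@H]2[C@@](C)(O)CC[C@@H]2/C(=C\[C@H](O)[C@@H]3OC3(C)C)C(=O)OC[C@@H]12 | target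

**Step count and risks**
Total steps: 17. Longest linear sequence: 13 steps (steps 4–8 and 10–17, from (S)-linalool).

Steps most likely to fail:

1. Step 15 (key step, new method). What may go wrong: zerovalent palladium may ionise the allylic C1–O ester, or the allyl–palladium intermediate may lose the carboxylate as a diene; the C13 alkoxide may close back onto the allyl unit; the ester may not reach the s-cis geometry needed for closure. Fallback with known chemistry, setting out from 19 and 6 and returning at 23: the bond is made before the ester exists and the ring is closed by lactonisation. Alcohol 6 is silylated (t-BuMe2SiCl, imidazole) to the tert-butyldimethylsilyl ether F1, which has no allylic leaving group. Intermolecular palladium-catalysed allyl–allyl cross-coupling of F1 with oxirane 19 (Pd2(dba)3, 1,2-(Ph2P)2C6H4, THF; bond at the γ-carbon of the boronate, same anti transfer of chirality) should give, through the borate F2 (not isolated), the open-chain ester F3. Bu4NF removes the three silyl groups and the 2-(trimethylsilyl)ethyl ester to give the trihydroxy acid F4, whose primary hydroxyl lactonises (2,4,6-trichlorobenzoyl chloride, Et3N, DMAP) to 23.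

2. Step 16. What may go wrong: the strain of the cyclononene may divert the ruthenium carbene into oligomerisation by cross-metathesis or into closure of a seven-membered ring onto the C11 methylene.

3. Step 12. What may go wrong: oxygen transfer to the electron-poor C12=C13 alkene next to the C14 oxirane may be slow and poorly face-selective (mismatched with the existing centre), and the vinyl group may be oxidised in competition. Fallback, setting out from 13 and returning at 19: the C12–C13 oxirane is built by ylide epoxidation instead. Conjugate hydroalumination of ynoate 13 (i-Bu2AlH, N-methylmorpholine N-oxide, THF, 0 °C) and trapping with formaldehyde should give the (2Z)-hydroxymethyl enoate F5. CBr4/PPh3 converts it to the allylic bromide F6, and tetrahydrothiophene to the sulfonium bromide F7. Separately, Sharpless epoxidation of 3-methylbut-2-en-1-ol (Ti(Oi-Pr)4, L-(+)-diethyl tartrate, t-BuOOH) gives the (2S)-epoxy alcohol F8, and Dess–Martin oxidation gives the (2R)-epoxy aldehyde F9. Corey–Chaykovsky-type epoxidation of F9 with the ylide from F7 (K2CO3, MeCN) should give the trans-oxirane by Felkin-type anti addition, which is 19.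

**Further compounds**
F1 | step 15 | tert-butyl(dimethyl){[(2E)-3-[(4,4,5,5-tetramethyl-1,3,2-dioxaborolan-2-yl)methyl]hexa-2,5-dien-1-yl]oxy}silane | CC(C)(C)[Si](C)(C)OC/C=C(\CB1OC(C)(C)C(C)(C)O1)CC=C
F2 | step 15 | pinacol borate of F3 at the side-chain oxygen | C=C(CC=C)[C@H](CO[Si](C)(C)C(C)(C)C)[C@H](CC[C@](C)(O[Si](CC)(CC)CC)C=C)/C(=C\[C@H](OB1OC(C)(C)C(C)(C)O1)[C@@H]1OC1(C)C)C(=O)OCC[Si](C)(C)C
F3 | step 15 | 2-(trimethylsilyl)ethyl (2E,3S,4R)-4-{[(tert-butyldimethylsilyl)oxy]methyl}-2-{(2S)-2-[(2S)-3,3-dimethyloxiran-2-yl]-2-hydroxyethylidene}-5-methylidene-3-{(3S)-3-methyl-3-[(triethylsilyl)oxy]pent-4-en-1-yl}oct-7-enoate | C=C(CC=C)[C@H](CO[Si](C)(C)C(C)(C)C)[C@H](CC[C@](C)(O[Si](CC)(CC)CC)C=C)/C(=C\[C@H](O)[C@@H]1OC1(C)C)C(=O)OCC[Si](C)(C)C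
F4 | step 15 | (2E,3S,4R)-2-{(2S)-2-[(2S)-3,3-dimethyloxiran-2-yl]-2-hydroxyethylidene}-3-[(3S)-3-hydroxy-3-methylpent-4-en-1-yl]-4-(hydroxymethyl)-5-methylideneoct-7-enoic acid | C=C(CC=C)[C@H](CO)[C@H](CC[C@](C)(O)C=C)/C(=C\[C@H](O)[C@@H]1OC1(C)C)C(O)=O
F5 | step 12 | 2-(trimethylsilyl)ethyl (2Z,6S)-2-(hydroxymethyl)-6-methyl-6-[(triethylsilyl)oxy]octa-2,7-dienoate | C=C[C@@](C)(O[Si](CC)(CC)CC)CC/C=C(/CO)C(=O)OCC[Si](C)(C)C
F6 | step 12 | 2-(trimethylsilyl)ethyl (2E,6S)-2-(bromomethyl)-6-methyl-6-[(triethylsilyl)oxy]octa-2,7-dienoate | C=C[C@@](C)(O[Si](CC)(CC)CC)CC/C=C(/CBr)C(=O)OCC[Si](C)(C)C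
F7 | step 12 | 1-{(2E,6S)-6-methyl-2-{[2-(trimethylsilyl)ethoxy]carbonyl}-6-[(triethylsilyl)oxy]octa-2,7-dien-1-yl}thiolan-1-ium bromide | C=C[C@@](C)(O[Si](CC)(CC)CC)CC/C=C(/C[S+]1CCCC1)C(=O)OCC[Si](C)(C)C.[Br-]
F8 | step 12 | [(2S)-3,3-dimethyloxiran-2-yl]methanol | OC[C@@H]1OC1(C)C
F9 | step 12 | (2R)-3,3-dimethyloxirane-2-carbaldehyde | O=C[C@@H]1OC1(C)C
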